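The route rests on a late C8–C9 disconnection of the 14-membered carbocycle (cembrane atoms C1–C14). One intramolecular Nozaki–Hiyama–Kishi reaction closes this ring last, with the C3–C4 oxirane already in place. It exploits the (Z)-C7=C8(C19H2OH)–C9(=O) hydroxymethyl enone of the large ring, whose geometry is stored beforehand in a 2-iodoallyl ether. The open-chain precursor is assembled from two monoterpenes: nerol supplies C2–C7 and, by Sharpless epoxidation, the cis-epoxide; (R)-citronellic acid supplies C9–C14 with the C12 stereocentre. Both isopropylidene termini are excised by ozonolysis, and an aldol condensation joins the halves at C1=C2.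

Key step: step 15

Remark on numbering: skeleton atoms are given cembrane numbers throughout (C1 carries the isopropyl group, C3/C4 the oxirane, C4 the methyl C18, C8 the hydroxymethyl carbon C19, C9 and C14 the ketones, C12 the methyl C20, C13 the hydroxyl).
Assumption: ethyl iodo(triphenylphosphoranylidene)acetate is a known, isolable reagent, made beforehand in one operation from commercial ethyl (triphenylphosphoranylidene)acetate and N-iodosuccinimide/K2CO3.

**Western half (C2–C8, C18, C19) from nerol**

Step 1
Reactants: 1 nerol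
Product: 2 (2S,3R)-2,3-epoxynerol
Conditions: Ti(OiPr)4 (cat.), L-(+)-diethyl tartrate (cat.), t-BuOOH, 4 Å MS, CH2Cl2, −20 °C
Reagents that add atoms: tert-butyl hydroperoxide, CC(C)(C)OO
Why: Sharpless asymmetric epoxidation: the titanium–L-(+)-tartrate complex binds the allylic hydroxyl and should deliver oxygen to one alkene face only, setting both oxirane centres as (2S,3R) (the later C3 and C4), with the cis relation of the two chain carbons fixed by the Z geometry of nerol, while the remote isopropylidene alkene has no directing group and stays intact.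

Step 2
Reactants: 2 (2S,3R)-2,3-epoxynerol
Product: 3 triethylsilyl ether of 2
Conditions: TESCl, imidazole, CH2Cl2, 0 °C
Reagents that add atoms: chlorotriethylsilane, CC[Si](Cl)(CC)CC
Why: Standard silylation of a primary alcohol; the TES ether masks the C2 oxygen through ozonolysis, olefination and reduction and is the one silyl ether that step 6 can oxidise directly.

Step 3
Reactants: 3 triethylsilyl ether of 2
Product: 6 ethyl (2Z)-2-iodo-5-[(2R,3S)-2-methyl-3-{[(triethylsilyl)oxy]methyl}oxiran-2-yl]pent-2-enoate, via ozonide 4 (not isolated), via aldehyde 5 (not isolated)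
Conditions: O3, CH2Cl2, −78 °C; Me2S, −78 °C → rt; concentrate; then Ph3P=C(I)CO2Et, CH2Cl2, rt
Reagents that add atoms: ethyl iodo(triphenylphosphoranylidene)acetate, CCOC(=O)C(I)=P(c1ccccc1)(c1ccccc1)c1ccccc1
Why: Ozonolysis with reductive work-up cuts off the isopropylidene end as acetone, and the Wittig reaction of the crude aldehyde with the stabilised α-iodo ylide should give mainly the (Z)-α-iodo enoate (ester trans to the chain, iodine cis to C6), which fixes the later C7=C8 geometry.

Step 4
Reactants: 6 the (Z)-α-iodo enoate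
Product: 7 (2Z)-2-iodo-5-[(2R,3S)-2-methyl-3-{[(triethylsilyl)oxy]methyl}oxiran-2-yl]pent-2-en-1-ol
Conditions: DIBAL-H, CH2Cl2, −78 °C; Rochelle salt work-up
Reagents that add atoms: none
Why: DIBAL-H 1,2-reduction of the enoate to the allylic alcohol (C19–OH) at low temperature should leave the vinyl iodide, the oxirane and the silyl ether untouched and keep the alkene geometry.

Step 5
Reactants: 7 the (Z)-2-iodoallylic alcohol
Product: 8 tert-butyldimethylsilyl ether of 7 (C2–OTES, C19–OTBS)
Conditions: TBSCl, imidazole, DMF, rt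
Reagents that add atoms: tert-butylchlorodimethylsilane, CC(C)(C)[Si](C)(C)Cl
Why: Standard silylation; the more robust TBS ether on C19 is needed to survive the selective oxidation of the TES ether and all later steps up to the final deprotection.

Step 6
Reactants: 8 the bis-silyl ether
Product: 10 (2R,3R)-3-[(3Z)-5-{[tert-butyl(dimethyl)silyl]oxy}-4-iodopent-3-en-1-yl]-3-methyloxirane-2-carbaldehyde, via sulfonium salt 9 (not isolated)
Conditions: (COCl)2, DMSO, CH2Cl2, −78 → −30 °C; then Et3N, −78 °C → rt
Reagents that add atoms: none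
Why: Swern oxidation applied directly to a primary triethylsilyl ether: activated DMSO attacks the TES-bearing oxygen with loss of the silyl group and gives the epoxy aldehyde in one operation, while the TBS ether is inert under these conditions and the oxirane centres are not touched.

**Eastern half (C9–C14, C20, isobutyl) from (R)-citronellic acid**

Step 7
Reactants: 11 (R)-citronellic acid; 12 (S)-4-benzyl-1,3-oxazolidin-2-one
Product: 14 (4S)-4-benzyl-3-[(3R)-3,7-dimethyloct-6-enoyl]-1,3-oxazolidin-2-one, via mixed anhydride 13 (not isolated)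
Conditions: PivCl, Et3N, THF, −20 °C; then 12, LiCl, rt
Reagents that add atoms: none
Why: Evans N-acylation through the mixed pivalic anhydride, which is attacked at the less hindered acyl group; the C3 centre of the acid (later C12, R) is not affected.

Step 8
Reactants: 14 the N-acyl oxazolidinone
Product: 16 (4S)-4-benzyl-3-[(2S,3R)-2-hydroxy-3,7-dimethyloct-6-enoyl]-1,3-oxazolidin-2-one, via sodium enolate 15 (not isolated)
Conditions: NaHMDS, THF, −78 °C; then 2-(phenylsulfonyl)-3-phenyloxaziridine, −78 °C; AcOH quench
Reagents that add atoms: 2-(phenylsulfonyl)-3-phenyloxaziridine, O=S(=O)(c1ccccc1)N1OC1c1ccccc1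
Why: Evans asymmetric enolate hydroxylation with the Davis oxaziridine: the chelated (Z)-sodium enolate is attacked on the face opposite the benzyl group, so the auxiliary should set the new carbinol centre as 2S (the later C13, syn to the C12 methyl in the zigzag chain).

Step 9
Reactants: 16 the α-hydroxy imide
Product: 17 (2S,3R)-2-hydroxy-N-methoxy-N,3,7-trimethyloct-6-enamide
Conditions: MeNH(OMe)·HCl, AlMe3, CH2Cl2, −15 → 0 °C; aq HCl work-up
Reagents that add atoms: N,O-dimethylhydroxylamine hydrochloride, CNOC.Cl
Why: Weinreb transamidation with the aluminium amide, directed to the exocyclic carbonyl by the free α-hydroxyl, should release the auxiliary 12 for recovery without epimerisation.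

Step 10
Reactants: 17 the hydroxy Weinreb amide
Product: 18 (2S,3R)-N-methoxy-N,3,7-trimethyl-2-[(triethylsilyl)oxy]oct-6-enamide
Conditions: TESOTf, 2,6-lutidine, CH2Cl2, −78 → 0 °C
Reagents that add atoms: triethylsilyl trifluoromethanesulfonate, CC[Si](CC)(CC)OS(=O)(=O)C(F)(F)F
Why: Silylation of the hindered secondary alcohol with the silyl triflate; the TES ether blocks the C13 oxygen for the enolate, mesylation and oxidation steps and comes off under the mildest fluoride conditions at the end.

Step 11
Reactants: 18 the silyloxy Weinreb amide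
Product: 19 (5S,6R)-2,6,10-trimethyl-5-[(triethylsilyl)oxy]undec-9-en-4-one
Conditions: i-BuMgBr, THF, 0 °C; aq NH4Cl
Reagents that add atoms: isobutylmagnesium bromide, CC(C)C[Mg]Br
Why: Weinreb ketone synthesis: the chelated tetrahedral adduct prevents over-addition and should give the isobutyl ketone (C14=O with C1 and the isopropyl group) without loss of the α-silyloxy centre.

**Union and end game**

Step 12
Reactants: 19 the isobutyl ketone; 10 the epoxy aldehyde
Product: 21 β-hydroxy ketone (C1–C2 aldol adduct; mixture of diastereomers at C1 and C2), via lithium enolate 20 (not isolated)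
Conditions: LDA, THF, −78 °C; then 10, −78 °C; aq NH4Cl
Reagents that add atoms: none
Why: Directed aldol addition: LDA should deprotonate the isobutyl CH2 (C1) rather than the hindered silyloxy-bearing methine C13, and the lithium enolate adds to the aldehyde only; the two new centres need no control because step 13 removes both.

Step 13
Reactants: 21 the aldol adduct
Product: 23 seco-enone with the (E)-C14(=O)–C1(iPr)=C2H–oxirane unit, via mesylate 22 (not isolated)
Conditions: MsCl, Et3N, CH2Cl2, 0 °C; then DBU, 0 °C → rt
Reagents that add atoms: none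
Why: Mesylation and E1cB elimination (aldol condensation) from either diastereomer should converge on the conjugated E-enone, in which C3 lies trans to the C14 carbonyl and cis to the isopropyl group, the Z isomer being disfavoured by the clash between acyl group and oxirane that twists the carbonyl out of conjugation.

Step 14
Reactants: 23 the seco-enone
Product: 25 seco-aldehyde (C9 aldehyde), via ozonide 24 (not isolated)
Conditions: O3 (1 equiv, Sudan Red 7B end point), CH2Cl2, −78 °C; then PPh3, −78 °C → rt
Reagents that add atoms: ozone, [O-][O+]=O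
Why: Chemoselective ozonolysis: the electron-rich isopropylidene alkene should react well before the enone alkene and the iodoalkene, both electron-poor, so that only the C9 aldehyde is unmasked.

Step 15
Reactants: 25 the seco-aldehyde
Product: 26 macrocyclic C9 allylic alcohol (14-membered ring; mixture of C9 epimers)
Conditions: CrCl2 (excess), NiCl2 (cat.), DMSO–THF, rt, high dilution (ca. 2 mM), slow addition of 25
Reagents that add atoms: none
Why: Ni(0), formed in situ from NiCl2 and Cr(II), inserts into the C8–I bond, transmetalation gives a configurationally stable alkenylchromium(III) species, and this adds intramolecularly to the C9 aldehyde to give the chromium alkoxide of 26. The reaction is a Nozaki–Hiyama–Kishi macrocyclisation, a well-precedented way of closing 12- to 16-membered carbocycles from iodoalkenyl aldehydes. The 14-membered ring (C1–C14) is closed by C8–C9 bond formation in an exo-trig 1,2-addition to the aldehyde carbonyl, the C=O lying outside the new ring, while the C3–C4 oxirane is already present and is not touched. The only new stereocentre, the C9 carbinol, is not controlled and need not be, because step 16 turns it into the ketone. The step needs chemoselectivity for the aldehyde over the C14 ketone, the epoxy enone and the silyl ethers, which the low basicity and aldehyde preference of alkenylchromium reagents should secure; retention of the C7=C8 geometry, which is the rule for trisubstituted alkenyl iodides; and ring closure over oligomerisation, which high dilution with slow addition secures and the three rigid units (E-enone, cis-oxirane, Z-alkene) should assist by folding the chain.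

Step 16
Reactants: 26 the macrocyclic allylic alcohol
Product: 27 macrocyclic 9,14-dione bis-silyl ether
Conditions: Dess–Martin periodinane, NaHCO3, CH2Cl2, 0 °C → rt
Reagents that add atoms: none
Why: Dess–Martin oxidation of the secondary allylic alcohol under buffered, non-basic conditions should give the (Z)-enone without isomerising the C7=C8 bond or opening the oxirane, and it merges both C9 epimers.

Step 17
Reactants: 27 the bis-silyl ether
Product: 28 (1E,3S,4R,7Z,12R,13S)-3,4-epoxy-13,19-dihydroxycembra-1,7-diene-9,14-dione (CNP0251075.1)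
Conditions: HF·pyridine, pyridine, THF, 0 °C → rt
Reagents that add atoms: none
Why: Buffered fluoride desilylation should remove the secondary TES and primary TBS ethers in one operation under conditions mild enough for the epoxy enone, the (Z)-enone and the α-hydroxy ketone.

**Compound list**

1 | nerol, (2Z)-3,7-dimethylocta-2,6-dien-1-ol | CC(C)=CCC/C(C)=C\CO | starting material
2 | (2S,3R)-2,3-epoxynerol, [(2S,3R)-3-methyl-3-(4-methylpent-3-en-1-yl)oxiran-2-yl]methanol | OC[C@@H]1O[C@]1(C)CCC=C(C)C | intermediate
3 | triethylsilyl ether of 2 | CC[Si](CC)(CC)OC[C@@H]1O[C@]1(C)CCC=C(C)C | intermediate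
4 | ozonide (1,2,4-trioxolane) of 3, epimers at the trioxolane CH, not isolated | CC[Si](CC)(CC)OC[C@@H]1O[C@]1(C)CCC2OOC(C)(C)O2 | intermediate
5 | 3-[(2R,3S)-2-methyl-3-{[(triethylsilyl)oxy]methyl}oxiran-2-yl]propanal, not isolated | CC[Si](CC)(CC)OC[C@@H]1O[C@]1(C)CCC=O | intermediate
6 | ethyl (2Z)-2-iodo-5-[(2R,3S)-2-methyl-3-{[(triethylsilyl)oxy]methyl}oxiran-2-yl]pent-2-enoate | CC[Si](CC)(CC)OC[C@@H]1O[C@]1(C)CC/C=C(\I)C(=O)OCC | intermediate
7 | (2Z)-2-iodo-5-[(2R,3S)-2-methyl-3-{[(triethylsilyl)oxy]methyl}oxiran-2-yl]pent-2-en-1-ol | CC[Si](CC)(CC)OC[C@@H]1O[C@]1(C)CC/C=C(\I)CO | intermediate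
8 | tert-butyldimethylsilyl ether of 7 (C2–OTES, C19–OTBS) | CC[Si](CC)(CC)OC[C@@H]1O[C@]1(C)CC/C=C(\I)CO[Si](C)(C)C(C)(C)C | intermediate
9 | alkoxydimethylsulfonium chloride derived from 8 at the C2 oxygen, not isolated | C[S+](C)OC[C@@H]1O[C@]1(C)CC/C=C(\I)CO[Si](C)(C)C(C)(C)C.[Cl-] | intermediate
10 | (2R,3R)-3-[(3Z)-5-{[tert-butyl(dimethyl)silyl]oxy}-4-iodopent-3-en-1-yl]-3-methyloxirane-2-carbaldehyde | O=C[C@@H]1O[C@]1(C)CC/C=C(\I)CO[Si](C)(C)C(C)(C)C | intermediate
11 | (R)-citronellic acid, (3R)-3,7-dimethyloct-6-enoic acid | CC(C)=CCC[C@@H](C)CC(O)=O | starting material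
12 | (S)-4-benzyl-1,3-oxazolidin-2-one | O=C1N[C@@H](Cc2ccccc2)CO1 | starting material
13 | (3R)-3,7-dimethyloct-6-enoic pivalic anhydride, not isolated | CC(C)=CCC[C@@H](C)CC(=O)OC(=O)C(C)(C)C | intermediate
14 | (4S)-4-benzyl-3-[(3R)-3,7-dimethyloct-6-enoyl]-1,3-oxazolidin-2-one | CC(C)=CCC[C@@H](C)CC(=O)N1[C@@H](Cc2ccccc2)COC1=O | intermediate
15 | sodium (Z)-enolate of 14, not isolated | CC(C)=CCC[C@@H](C)/C=C(\[O-])N1[C@@H](Cc2ccccc2)COC1=O.[Na+] | intermediate
16 | (4S)-4-benzyl-3-[(2S,3R)-2-hydroxy-3,7-dimethyloct-6-enoyl]-1,3-oxazolidin-2-one | CC(C)=CCC[C@@H](C)[C@H](O)C(=O)N1[C@@H](Cc2ccccc2)COC1=O | intermediate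
17 | (2S,3R)-2-hydroxy-N-methoxy-N,3,7-trimethyloct-6-enamide | CC(C)=CCC[C@@H](C)[C@H](O)C(=O)N(C)OC | intermediate
18 | (2S,3R)-N-methoxy-N,3,7-trimethyl-2-[(triethylsilyl)oxy]oct-6-enamide | CC(C)=CCC[C@@H](C)[C@H](O[Si](CC)(CC)CC)C(=O)N(C)OC | intermediate
19 | (5S,6R)-2,6,10-trimethyl-5-[(triethylsilyl)oxy]undec-9-en-4-one | CC(C)=CCC[C@@H](C)[C@H](O[Si](CC)(CC)CC)C(=O)CC(C)C | intermediate
20 | lithium enolate of 19 towards C1, not isolated | CC(C)=CCC[C@@H](C)[C@H](O[Si](CC)(CC)CC)C([O-])=CC(C)C.[Li+] | intermediate
21 | aldol adduct of 19 and 10, β-hydroxy ketone with C2–OH, mixture at C1 and C2 | CC(C)=CCC[C@@H](C)[C@H](O[Si](CC)(CC)CC)C(=O)C(C(C)C)C(O)[C@@H]1O[C@]1(C)CC/C=C(\I)CO[Si](C)(C)C(C)(C)C | intermediate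
22 | C2 mesylate of 21, not isolated | CC(C)=CCC[C@@H](C)[C@H](O[Si](CC)(CC)CC)C(=O)C(C(C)C)C(OS(C)(=O)=O)[C@@H]1O[C@]1(C)CC/C=C(\I)CO[Si](C)(C)C(C)(C)C | intermediate
23 | seco-enone: (1E)-enone, cis-3,4-oxirane, (7Z)-8-iodoalkene, C19–OTBS, C13–OTES, terminal isopropylidene | CC(C)=CCC[C@@H](C)[C@H](O[Si](CC)(CC)CC)C(=O)/C(C(C)C)=C/[C@@H]1O[C@]1(C)CC/C=C(\I)CO[Si](C)(C)C(C)(C)C | intermediate
24 | ozonide of 23 at the isopropylidene alkene, not isolated | CC1(C)OOC(CC[C@@H](C)[C@H](O[Si](CC)(CC)CC)C(=O)/C(C(C)C)=C/[C@@H]2O[C@]2(C)CC/C=C(\I)CO[Si](C)(C)C(C)(C)C)O1 | intermediate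
25 | seco-aldehyde: C9 aldehyde of the chain of 23 | O=CCC[C@@H](C)[C@H](O[Si](CC)(CC)CC)C(=O)/C(C(C)C)=C/[C@@H]1O[C@]1(C)CC/C=C(\I)CO[Si](C)(C)C(C)(C)C | intermediate
26 | macrocyclic C9 alcohol: 14-membered ring, C9–OH (epimers), C14 ketone, C13–OTES, C19–OTBS | CC(C)/C1=C\[C@@H]2O[C@]2(C)CC/C=C(/CO[Si](C)(C)C(C)(C)C)C(O)CC[C@@H](C)[C@H](O[Si](CC)(CC)CC)C1=O | intermediate
27 | macrocyclic 9,14-dione with C13–OTES and C19–OTBS | CC(C)/C1=C\[C@@H]2O[C@]2(C)CC/C=C(/CO[Si](C)(C)C(C)(C)C)C(=O)CC[C@@H](C)[C@H](O[Si](CC)(CC)CC)C1=O | intermediate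
28 | (1E,3S,4R,7Z,12R,13S)-3,4-epoxy-13,19-dihydroxycembra-1,7-diene-9,14-dione, CNP0251075.1 | CC(C)/C1=C\[C@@H]2O[C@]2(C)CC/C=C(/CO)C(=O)CC[C@@H](C)[C@H](O)C1=O | target

**Count and risks**

Total step count: 17. Longest linear sequence: 12 steps (steps 1–6 and 12–17, from nerol); the citronellic acid branch is 5 steps (7–11).

Steps most likely to fail:

1. Step 15 (ring closure). Cr(II) may reduce the γ,δ-epoxy enone by single-electron transfer, low-valent nickel may open the vinyl oxirane, or oligomerisation may compete with cyclisation. The fallback sets out from 25 and removes the enone before the metals are added. Selective reduction of the C14 ketone beside the aldehyde (NaBH4, CeCl3·7H2O, aqueous EtOH, −15 °C, the aldehyde being masked in situ as its hydrate) should give the C14 allylic alcohol seco-aldehyde F1. The same Ni/Cr ring closure on F1 would give the macrocyclic C9,C14-diol F2. Dess–Martin oxidation of both allylic alcohols of F2 comes back to the route at 27.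

2. Step 13 (aldol dehydration). The E1cB elimination may give E/Z mixtures at C1=C2, DBU may epimerise C13, or γ-deprotonation may open the oxirane. The fallback sets out from 18 and replaces steps 11–13 by an olefination. Acylation of lithiated dimethyl (2-methylpropyl)phosphonate (n-BuLi, THF, −78 °C) by 18 should give the α-isopropyl β-ketophosphonate F3. Its Horner–Wadsworth–Emmons reaction with aldehyde 10 under Masamune–Roush conditions (LiCl, i-Pr2NEt, MeCN) comes back to the route at 23.

3. Step 14 (ozonolysis). Ozone may also attack the iodoalkene or the enone alkene, or over-oxidise the new aldehyde. The fallback sets out from 23. Osmium-catalysed dihydroxylation (OsO4 cat., NMO, acetone–water), which prefers the unhindered electron-rich isopropylidene alkene, should give the terminal 1,2-diol F4. Glycol cleavage of F4 with NaIO4 comes back to the route at 25.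

Further compounds
F1 | step 15 | C14 allylic alcohol seco-aldehyde (C14–OH epimers; otherwise as 25) | O=CCC[C@@H](C)[C@H](O[Si](CC)(CC)CC)C(O)/C(C(C)C)=C/[C@@H]1O[C@]1(C)CC/C=C(\I)CO[Si](C)(C)C(C)(C)C
F2 | step 15 | macrocyclic C9,C14-diol (epimers at C9 and C14; C13–OTES, C19–OTBS) | CC(C)/C1=C\[C@@H]2O[C@]2(C)CC/C=C(/CO[Si](C)(C)C(C)(C)C)C(O)CC[C@@H](C)[C@H](O[Si](CC)(CC)CC)C1O
F3 | step 13 | dimethyl [(5S,6R)-2,6,10-trimethyl-4-oxo-5-[(triethylsilyl)oxy]undec-9-en-3-yl]phosphonate (epimers at C3) | CC(C)=CCC[C@@H](C)[C@H](O[Si](CC)(CC)CC)C(=O)C(C(C)C)P(=O)(OC)OC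
F4 | step 14 | terminal 1,2-diol of 23 (C9 secondary and tertiary carbinol; epimers at C9) | CC(C)(O)C(O)CC[C@@H](C)[C@H](O[Si](CC)(CC)CC)C(=O)/C(C(C)C)=C/[C@@H]1O[C@]1(C)CC/C=C(\I)CO[Si](C)(C)C(C)(C)C
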